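**Fixed catalyst.** The catalyst stands at 1.5 mM in the flask and in the epsilon, theta and eta runs, so you can read the effect of the other charges from these runs.

| setting | epsilon | theta | eta | flask |
|---|---|---|---|---|
| starting material | 0.30 M | 0.30 M | 0.45 M | 0.30 M |
| protic impurity | 0.045 M | 0.068 M | 0.090 M | 0.0900 M |
| catalyst | 1.5 mM | 1.5 mM | 1.5 mM | 1.5 mM |
| remark | run made earlier | run made earlier | run made earlier |  |
| time |  |  |  | 5.0 d |

- epsilon (time / d: target / %, starting material / %): 1.25: 52.8, 3.7; 2.50: 56.2, 0; 4.00: 55.5, 0; 5.00: 55.7, 0.1; 6.00: 56.7, 0.1
- theta (time / d: target / %, starting material / %): 0.500: 37.3, 17.6; 1.67: 50.5, 1.0; 3.00: 51.6, 0; 4.00: 51.5, 0.2; 6.00: 52.1, 0.1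
- eta (time / d: target / %, starting material / %): 0.500: 33.2, 14.5; 1.67: 45.7, 1.9; 3.00: 48.2, 0.4; 4.00: 47.1, 0; 6.00: 48.2, 0

(readings scatter by 0.5 percentage points)

- the analysis behind the earlier runs scatters by 0.5 percentage points, standard deviation
- the reaction counts as stopped when no species that holds the starting material changes by six tenths of a point or more over the second half of the time

- the state of affairs at 5.0 d: stopped, and by what, or still going (no working catalyst is left / it is still moving / all of the starting material has reacted)
- amount of target at 5.0 d, in percent of the starting material charged

**The load.** I assume that the protic impurity takes starting material one for one, and that the catalyst's route to target competes with a loss. So I use the load, the starting material the impurity leaves per catalyst, 140 in the flask. The kept share (selectivity) is the target as a part of that remainder.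

**Flask against eta.** The theta run reads load 155 and keeps 67.4 %. The eta run reads load 240 and keeps 60.2 %. The flask shares eta's impurity and catalyst, but the impurity leaves it 70.0 % of its charge, against 80.0 % in eta. Its load is lower, so the line through both runs lets it keep 68.6 %. That gives 48.0 % target, close to eta's last reading, with a smaller remainder than eta's and a larger share offsetting each other. Theta, charged like the flask with starting material and catalyst but with less impurity, reads 0 % starting material at 3.00 d, so I expect none in the flask at 5.0 d.

**The result.** The forecast, on a different ground (“the yield seems to follow absolute impurity level”), says all of the starting material has reacted, with 48 % target. The flask gives: all of the starting material has reacted, with 48.4 % target.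

    starting material + protic impurity → quenched substrate (k = 0.164 L mol⁻¹ min⁻¹)
    2 starting material → self-condensation product (k = 0.00307 L mol⁻¹ min⁻¹)
    starting material + catalyst → catalyst + target (k = 0.891 L mol⁻¹ min⁻¹)

**Less catalyst.** The flask kept 69.1 % at load 140. Now charge a neighbour flask with 0.900 mM catalyst. Its load rises to 233, close to eta's, and the same line gives a kept share of 60.8 %, hence 42.6 % target. The neighbour flask gives 41.2 % target, with quenched substrate at 30.0 % and self-condensation product at 28.7 %, against 21.6 % in the flask.

Readings and results come from a simulation from invented constants; the scatter is artificial.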